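The two silyl ethers and the C8 acetal come off last. Ring B is then cut in one stroke at C1'–C2', C2'–C3', C4'–C5' and C5'–C6', which leaves a chroman-3-yl α-diazo enone and a prenyl-bearing siloxyalkyne.
This cut is possible because ring B carries chroman C3 on C1', OH on C2', prenyl on C3', OH on C4' and only hydrogen on C5' and C6'. A 4-substituted vinylketene and a 1-siloxyalkyne produce exactly this pattern, with the two oxygens differentiated.
The diazo enone goes back by diazo transfer, cross-metathesis and Zweifel vinylation (C3–C1') to a 3-boryl chroman. That goes back to a 2H-chromene, cut at C4–C4a and O1–C2 into propargyl bromide and a phloroglucinaldehyde ether.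
In the forward direction ring A is bought, pyran ring C closes by gold-catalysed hydroarylation, and the four-carbon chain is grown on C3. The alkyne comes in one step from an ester, and ring B closes third from the end.
The single stereocentre C3 is set by ligand-controlled copper-catalysed protoboration of the chromene. Boron is then exchanged for carbon with retention, and no later step touches C3.

Key step: step 11

Assumption: the (R,R) antipode of Ph-BPE is taken to deliver boron to the alkene face that gives the (3S)-boronate; both antipodes are sold, so the ligand is swapped if a trial run shows the opposite sense.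
Abbreviations: TIPS = triisopropylsilyl; Bpin = 4,4,5,5-tetramethyl-1,3,2-dioxaborolan-2-yl; Chr = (3R)-8-(1,3-dioxolan-2-yl)-5-methoxy-7-(triisopropylsilyloxy)chroman-3-yl, with C3 arranged in space as in the target. All acetal-bearing intermediates are purified on triethylamine-deactivated silica gel.

Step 1
Reactants: 1 2,4,6-trihydroxybenzaldehyde
Product: 2 2,6-dihydroxy-4-methoxybenzaldehyde
Conditions: Me2SO4 (1.0 equiv), K2CO3 (1.0 equiv), acetone, rt
Reagents that add atoms: dimethyl sulfate, COS(=O)(=O)OC
Why: Williamson O-methylation, in which the 4-OH is the most acidic hydroxyl and the only one not tied to the formyl oxygen by a hydrogen bond, so one equivalent of a hard methylating agent should react there first.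

Step 2
Reactants: 2 2,6-dihydroxy-4-methoxybenzaldehyde; 3 propargyl bromide
Product: 4 2-hydroxy-4-methoxy-6-(prop-2-yn-1-yloxy)benzaldehyde
Conditions: K2CO3 (1.1 equiv), acetone, 56 °C
Reagents that add atoms: none
Why: Williamson etherification of a symmetric bis-phenol, in which the hydroxyl left after the first alkylation is locked in a strong hydrogen bond to C=O and should resist a second alkylation.

Step 3
Reactants: 4 2-hydroxy-4-methoxy-6-(prop-2-yn-1-yloxy)benzaldehyde
Product: 5 4-methoxy-2-(prop-2-yn-1-yloxy)-6-(triisopropylsilyloxy)benzaldehyde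
Conditions: i-Pr3SiOTf, 2,6-lutidine, CH2Cl2, 0 °C
Reagents that add atoms: triisopropylsilyl triflate, CC(C)[Si](C(C)C)(C(C)C)OS(=O)(=O)C(F)(F)F
Why: Phenol silylation with a silyl triflate and a hindered base overcomes the hydrogen bond, and the aryl TIPS ether is chosen because it should survive the alkoxide, Grignard and amide-base steps ahead yet leave with fluoride at the end.

Step 4
Reactants: 5 4-methoxy-2-(prop-2-yn-1-yloxy)-6-(triisopropylsilyloxy)benzaldehyde
Product: 6 5-methoxy-7-(triisopropylsilyloxy)-2H-chromene-8-carbaldehyde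
Conditions: Ph3PAuNTf2 (3 mol %), ClCH2CH2Cl, 60 °C
Reagents that add atoms: none
Why: Intramolecular 6-endo-dig hydroarylation of an aryl propargyl ether, in which cationic monovalent gold activates the alkyne and the only free ortho carbon (ortho to OMe, para to OTIPS, the other ortho site blocked by CHO) attacks it to close ring C.

Step 5
Reactants: 6 5-methoxy-7-(triisopropylsilyloxy)-2H-chromene-8-carbaldehyde
Product: 7 8-(1,3-dioxolan-2-yl)-5-methoxy-7-(triisopropylsilyloxy)-2H-chromene
Conditions: (Me3SiOCH2)2, Me3SiOTf (5 mol %), CH2Cl2, −78 → −30 °C; pyridine quench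
Reagents that add atoms: 1,2-bis(trimethylsilyloxy)ethane, C[Si](C)(C)OCCO[Si](C)(C)C
Why: Noyori acetalisation works under water-free kinetic conditions and so suits an electron-rich, doubly ortho-substituted aldehyde whose Dean–Stark equilibrium is poor, and the acetal shields the formyl group from boryl copper, Grignard reagent, amide base and light.

Step 6
Reactants: 7 8-(1,3-dioxolan-2-yl)-5-methoxy-7-(triisopropylsilyloxy)-2H-chromene
Product: 8 (3S)-8-(1,3-dioxolan-2-yl)-5-methoxy-3-Bpin-7-(triisopropylsilyloxy)chroman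
Conditions: CuCl (5 mol %), (R,R)-Ph-BPE (6 mol %), NaOt-Bu (10 mol %), B2pin2 (1.2 equiv), MeOH (2 equiv), THF, rt
Reagents that add atoms: bis(pinacolato)diboron, CC1(C)OB(OC1(C)C)B1OC(C)(C)C(C)(C)O1
Why: Copper-catalysed enantioselective protoboration of an aryl-conjugated cyclic alkene, known for 2H-chromenes and 1,2-dihydronaphthalenes: the ligated boryl copper species adds syn with copper on benzylic C4 and boron on C3, methanol protonates the C–Cu bond, and the C2-symmetric bisphosphine selects the alkene face and thereby sets C3 (descriptor S because boron ranks below carbon).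

Step 7
Reactants: 8 (3S)-8-(1,3-dioxolan-2-yl)-5-methoxy-3-Bpin-7-(triisopropylsilyloxy)chroman; 9 vinylmagnesium bromide
Product: 12 (3R)-8-(1,3-dioxolan-2-yl)-3-ethenyl-5-methoxy-7-(triisopropylsilyloxy)chroman, via vinyl borate 10 (not isolated), via iodoalkyl boronate 11 (not isolated)
Conditions: CH2=CHMgBr (1.3 equiv), THF/DMSO 1:1, 0 °C → rt; I2, THF, 0 °C; NaOMe, MeOH, 0 °C → rt
Reagents that add atoms: iodine, [I][I] (its atom is carried only by intermediate 11)
Why: Zweifel olefination, in which the Grignard reagent forms borate 10, iodine activates the vinyl group so that C3 migrates from boron to carbon with retention to give 11, and methoxide triggers anti elimination of boron and iodide, so C–vinyl takes the place of C–B in space (the descriptor becomes R only through the priority rules).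

Step 8
Reactants: 12 (3R)-8-(1,3-dioxolan-2-yl)-3-ethenyl-5-methoxy-7-(triisopropylsilyloxy)chroman; 13 methyl vinyl ketone
Product: 14 (E)-4-Chr-but-3-en-2-one
Conditions: 13 (4 equiv), second-generation Grubbs catalyst (5 mol %), CH2Cl2, 40 °C
Reagents that add atoms: none
Why: Olefin cross-metathesis of a terminal alkene and an electron-poor enone, a pairing in which the enone barely homodimerises and the E-alkene is favoured thermodynamically, while C3 takes no part and no prenyl group is yet present to interfere.

Step 9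
Reactants: 14 (E)-4-Chr-but-3-en-2-one
Product: 16 (E)-1-diazo-4-Chr-but-3-en-2-one, via trifluoroacetyl diketone 15 (not isolated)
Conditions: LiN(SiMe3)2, THF, −78 °C; CF3CO2CH2CF3, −78 °C; cold sat. aq NH4Cl work-up; then MsN3, Et3N, H2O (1 equiv), MeCN, rt
Reagents that add atoms: methanesulfonyl azide, CS(=O)(=O)N=[N+]=[N-]; 2,2,2-trifluoroethyl trifluoroacetate, O=C(OCC(F)(F)F)C(F)(F)F (its CF3CO group is carried only by intermediate 15)
Why: Detrifluoroacetylative diazo transfer (Danheiser protocol), in which the hindered amide base removes a proton kinetically from the α'-methyl group rather than the γ-hydrogen on C3, trifluoroacetylation gives the activated diketone 15, and the sulfonyl azide with Et3N transfers N2 with loss of the trifluoroacetyl group, so C3 should not epimerise and the δ-aryloxide should not be expelled.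

Step 10
Reactants: 17 ethyl 4-methylpent-3-enoate
Product: 20 5-methyl-1-(triisopropylsilyloxy)hex-4-en-1-yne, via dibromo enolate 18 (not isolated), via lithium ynolate 19 (not isolated)
Conditions: CH2Br2, lithium 2,2,6,6-tetramethylpiperidide, THF, −78 °C; add 17; n-BuLi, −78 °C → rt; i-Pr3SiCl, −78 → 0 °C
Reagents that add atoms: dibromomethane, BrCBr; chlorotriisopropylsilane, CC(C)[Si](Cl)(C(C)C)C(C)C
Why: Kowalski ester homologation stopped at the ynolate, in which LiCHBr2 is acylated by the ester, dibromo enolate 18 undergoes Br–Li exchange and a carbenoid 1,2-shift of the prenyl group to give ynolate 19, and the bulky chlorosilane traps 19 on oxygen rather than on carbon.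

Step 11
Reactants: 16 (E)-1-diazo-4-Chr-but-3-en-2-one; 20 5-methyl-1-(triisopropylsilyloxy)hex-4-en-1-yne
Product: 24 6-Chr-2-(3-methylbut-2-en-1-yl)-3-(triisopropylsilyloxy)phenol, the (3R)-isoflavan having free 2'-OH plus 3'-prenyl plus 4'-OTIPS, via vinylketene 21 (not isolated), via cyclobutenone 22 (not isolated), via dienylketene 23 (not isolated)
Conditions: 20 (1.5 equiv), degassed toluene (0.1 M), hν (medium-pressure Hg lamp, Pyrex filter), rt; then 110 °C
Reagents that add atoms: none
Why: On excitation 16 loses N2 while its alkenyl group moves from the carbonyl carbon to the former diazo carbon (Wolff rearrangement, new C5'–C6' bond), so E-vinylketene 21 has chroman C3 on its remote alkene terminus. The nucleophilic, prenyl-bearing carbon of 20 attacks the ketene carbonyl carbon and the oxygen-bearing alkyne carbon closes onto the ketene α-carbon, a polarity-matched (2+2) addition that forms C2'–C3' and C4'–C5' in cyclobutenone 22. Heat and residual light cleave the old C2'–C5' bond of 22 by reversible 4π electrocyclic opening to dienylketene 23, and ring B then closes by 6π electrocyclisation between the ketene carbon and the alkene terminus (C1'–C2'), followed by tautomerisation to the phenol. This is the diazo ketone (second-generation) form of the Danheiser benzannulation, for which α-diazo enones and triisopropylsiloxyalkynes are established partners that give resorcinol monosilyl ethers. No lasting stereocentre is made, since the sp3 ring carbon of 22 is erased on opening, and C3 from step 6 stays a spectator because neither acid nor base is present and the E-geometry holds its hydrogen out of reach of a 1,5-shift to the ketene. The step needs regioselectivity, secured by the donor oxygen of 20, which places prenyl between the free 2'-OH and the 4'-OTIPS group, and chemoselectivity for the alkyne over the prenyl alkene, secured by the far higher nucleophilicity of the ynol ether; toluene and the Pyrex filter keep HCl and short-wave light away from the acetal and ring A.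

Step 12
Reactants: 24 6-Chr-2-(3-methylbut-2-en-1-yl)-3-(triisopropylsilyloxy)phenol
Product: 25 (3R)-3-[2-hydroxy-3-(3-methylbut-2-en-1-yl)-4-(triisopropylsilyloxy)phenyl]-5-methoxy-7-(triisopropylsilyloxy)chroman-8-carbaldehyde
Conditions: pyridinium p-toluenesulfonate (cat.), acetone/H2O 10:1, rt
Reagents that add atoms: water, O
Why: Acid-catalysed acetal hydrolysis, in which the trioxygenated ring A stabilises the oxocarbenium ion so strongly that a very weak acid should suffice, well below the acidity that would cyclise the ortho-prenylphenol or cleave an aryl TIPS ether.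

Step 13
Reactants: 25 (3R)-3-[2-hydroxy-3-(3-methylbut-2-en-1-yl)-4-(triisopropylsilyloxy)phenyl]-5-methoxy-7-(triisopropylsilyloxy)chroman-8-carbaldehyde
Product: 26 (3R)-3-[2,4-dihydroxy-3-(3-methylbut-2-en-1-yl)phenyl]-7-hydroxy-5-methoxychroman-8-carbaldehyde (CNP0399843.1)
Conditions: Bu4NF (2.5 equiv), AcOH (2.5 equiv), THF, 0 °C
Reagents that add atoms: none
Why: Fluoride-induced cleavage of both aryl silyl ethers, buffered by acetic acid so that the phenoxides are protonated at once and the aldehyde, the prenyl group and the non-acidic C3–H are left alone.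

Compound list
1 | 2,4,6-trihydroxybenzaldehyde | O=Cc1c(O)cc(O)cc1O | starting material
2 | 2,6-dihydroxy-4-methoxybenzaldehyde | COc1cc(O)c(C=O)c(O)c1 | intermediate
3 | propargyl bromide (3-bromoprop-1-yne) | C#CCBr | starting material
4 | 2-hydroxy-4-methoxy-6-(prop-2-yn-1-yloxy)benzaldehyde | COc1cc(O)c(C=O)c(OCC#C)c1 | intermediate
5 | 4-methoxy-2-(prop-2-yn-1-yloxy)-6-(triisopropylsilyloxy)benzaldehyde | COc1cc(O[Si](C(C)C)(C(C)C)C(C)C)c(C=O)c(OCC#C)c1 | intermediate
6 | 5-methoxy-7-(triisopropylsilyloxy)-2H-chromene-8-carbaldehyde | COc1cc(O[Si](C(C)C)(C(C)C)C(C)C)c(C=O)c2c1C=CCO2 | intermediate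
7 | 8-(1,3-dioxolan-2-yl)-5-methoxy-7-(triisopropylsilyloxy)-2H-chromene | COc1cc(O[Si](C(C)C)(C(C)C)C(C)C)c(C3OCCO3)c2c1C=CCO2 | intermediate
8 | (3S)-8-(1,3-dioxolan-2-yl)-5-methoxy-3-(4,4,5,5-tetramethyl-1,3,2-dioxaborolan-2-yl)-7-(triisopropylsilyloxy)chroman | COc1cc(O[Si](C(C)C)(C(C)C)C(C)C)c(C3OCCO3)c2c1C[C@H](B3OC(C)(C)C(C)(C)O3)CO2 | intermediate
9 | vinylmagnesium bromide | C=C[Mg]Br | starting material
10 | bromomagnesium salt of the (3S)-chroman-3-yl(vinyl)(pinacolato)borate derived from 8 | COc1cc(O[Si](C(C)C)(C(C)C)C(C)C)c(C3OCCO3)c2c1C[C@H]([B-]3(C=C)OC(C)(C)C(C)(C)O3)CO2.[Mg+]Br | intermediate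
11 | (3R)-8-(1,3-dioxolan-2-yl)-3-[2-iodo-1-Bpin-ethyl]-5-methoxy-7-(triisopropylsilyloxy)chroman, both epimers at the boron-bearing carbon | COc1cc(O[Si](C(C)C)(C(C)C)C(C)C)c(C3OCCO3)c2c1C[C@H](C(CI)B3OC(C)(C)C(C)(C)O3)CO2 | intermediate
12 | (3R)-8-(1,3-dioxolan-2-yl)-3-ethenyl-5-methoxy-7-(triisopropylsilyloxy)chroman | COc1cc(O[Si](C(C)C)(C(C)C)C(C)C)c(C3OCCO3)c2c1C[C@H](C=C)CO2 | intermediate
13 | methyl vinyl ketone (but-3-en-2-one) | CC(=O)C=C | starting material
14 | (E)-4-[(3R)-8-(1,3-dioxolan-2-yl)-5-methoxy-7-(triisopropylsilyloxy)chroman-3-yl]but-3-en-2-one | COc1cc(O[Si](C(C)C)(C(C)C)C(C)C)c(C3OCCO3)c2c1C[C@H](/C=C/C(C)=O)CO2 | intermediate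
15 | (E)-1,1,1-trifluoro-6-[(3R)-8-(1,3-dioxolan-2-yl)-5-methoxy-7-(triisopropylsilyloxy)chroman-3-yl]hex-5-ene-2,4-dione | COc1cc(O[Si](C(C)C)(C(C)C)C(C)C)c(C3OCCO3)c2c1C[C@H](/C=C/C(=O)CC(=O)C(F)(F)F)CO2 | intermediate
16 | (E)-1-diazo-4-[(3R)-8-(1,3-dioxolan-2-yl)-5-methoxy-7-(triisopropylsilyloxy)chroman-3-yl]but-3-en-2-one | COc1cc(O[Si](C(C)C)(C(C)C)C(C)C)c(C3OCCO3)c2c1C[C@H](/C=C/C(=O)C=[N+]=[N-])CO2 | intermediate
17 | ethyl 4-methylpent-3-enoate | CCOC(=O)CC=C(C)C | starting material
18 | lithium 1,1-dibromo-5-methylhexa-1,4-dien-2-olate | CC(C)=CCC([O-])=C(Br)Br.[Li+] | intermediate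
19 | lithium 5-methylhex-4-en-1-yn-1-olate | CC(C)=CCC#C[O-].[Li+] | intermediate
20 | 5-methyl-1-(triisopropylsilyloxy)hex-4-en-1-yne | CC(C)=CCC#CO[Si](C(C)C)(C(C)C)C(C)C | intermediate
21 | (E)-4-[(3R)-8-(1,3-dioxolan-2-yl)-5-methoxy-7-(triisopropylsilyloxy)chroman-3-yl]buta-1,3-dien-1-one (vinylketene) | COc1cc(O[Si](C(C)C)(C(C)C)C(C)C)c(C3OCCO3)c2c1C[C@H](/C=C/C=C=O)CO2 | intermediate
22 | 4-{(E)-2-[(3R)-8-(1,3-dioxolan-2-yl)-5-methoxy-7-(triisopropylsilyloxy)chroman-3-yl]ethenyl}-2-(3-methylbut-2-en-1-yl)-3-(triisopropylsilyloxy)cyclobut-2-en-1-one, both epimers at the sp3 ring carbon | COc1cc(O[Si](C(C)C)(C(C)C)C(C)C)c(C3OCCO3)c2c1C[C@H](/C=C/C3C(=O)C(CC=C(C)C)=C3O[Si](C(C)C)(C(C)C)C(C)C)CO2 | intermediate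
23 | (3E,5E)-6-[(3R)-8-(1,3-dioxolan-2-yl)-5-methoxy-7-(triisopropylsilyloxy)chroman-3-yl]-2-(3-methylbut-2-en-1-yl)-3-(triisopropylsilyloxy)hexa-1,3,5-trien-1-one (dienylketene, ketene carbon and diene terminus on the same side) | COc1cc(O[Si](C(C)C)(C(C)C)C(C)C)c(C3OCCO3)c2c1C[C@H](/C=C/C=C(O[Si](C(C)C)(C(C)C)C(C)C)\C(CC=C(C)C)=C=O)CO2 | intermediate
24 | 6-[(3R)-8-(1,3-dioxolan-2-yl)-5-methoxy-7-(triisopropylsilyloxy)chroman-3-yl]-2-(3-methylbut-2-en-1-yl)-3-(triisopropylsilyloxy)phenol | COc1cc(O[Si](C(C)C)(C(C)C)C(C)C)c(C3OCCO3)c2c1C[C@H](c1ccc(O[Si](C(C)C)(C(C)C)C(C)C)c(CC=C(C)C)c1O)CO2 | intermediate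
25 | (3R)-3-[2-hydroxy-3-(3-methylbut-2-en-1-yl)-4-(triisopropylsilyloxy)phenyl]-5-methoxy-7-(triisopropylsilyloxy)chroman-8-carbaldehyde | COc1cc(O[Si](C(C)C)(C(C)C)C(C)C)c(C=O)c2c1C[C@H](c1ccc(O[Si](C(C)C)(C(C)C)C(C)C)c(CC=C(C)C)c1O)CO2 | intermediate
26 | (3R)-3-[2,4-dihydroxy-3-(3-methylbut-2-en-1-yl)phenyl]-7-hydroxy-5-methoxychroman-8-carbaldehyde | COc1cc(O)c(C=O)c2c1C[C@H](c1ccc(O)c(CC=C(C)C)c1O)CO2 | target

Total step count: 13. Longest linear sequence: 12 (steps 1–9 and 11–13). Step 10 is a one-step side branch.

Steps most likely to fail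

Step 11, the benzannulation.
- **What may go wrong:** Light may isomerise the enone double bond before nitrogen is lost, and a Z-vinylketene could then take up the C3 hydrogen in a 1,5-shift and erase the stereocentre. Ring A may act as an inner filter or degrade. Adventitious acid may strip the acetal. The phenol formed may capture the ketene.
- **Fallback:** The same vinylketene 21 is generated without light, setting out from 12. Cross-metathesis with but-3-enoic acid (second-generation Grubbs catalyst, CH2Cl2, 40 °C) should give (E)-4-Chr-but-3-enoic acid F1. 1-Chloro-N,N,2-trimethylprop-1-en-1-amine (Ghosez reagent, CH2Cl2, 0 °C) converts it under neutral conditions into (E)-4-Chr-but-3-enoyl chloride F2.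
- **Return to the route:** Slow addition of Et3N to F2 and 20 in toluene at 80–110 °C releases 21 by dehydrochlorination at the doubly activated α-carbon. The (2+2) addition, 4π opening and 6π closure then run thermally, and the route is rejoined at 24.

Step 6, the protoboration.
- **What may go wrong:** The three donor oxygens of ring A make the styrene-type alkene a weak acceptor for the boryl copper species, so turnover may stall. The peri 5-OMe group next to C4 may erode facial selectivity.
- **Fallback:** Reagent control by Brown asymmetric hydroboration replaces catalysis, setting out from 7. Diisopinocampheylborane in THF at −25 to 0 °C should place boron on C3, the site favoured both by the aryl group and by the allylic oxygen. It is drawn here from (+)-α-pinene, and the pinene antipode is fixed by a trial run. The product is the [(3S)-chroman-3-yl]bis(isopinocampheyl)borane F3.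
- **Return to the route:** Acetaldehyde expels both pinene units and leaves the diethyl (3S)-chroman-3-ylboronate F4. Transesterification with pinacol rejoins the route at 8.

Step 7, the Zweifel olefination.
- **What may go wrong:** The borate may fragment by loss of the β-aryloxide, opening ring C before migration. Iodine may also attack C6 of the electron-rich ring A instead of the vinyl group.
- **Fallback:** One-carbon Matteson homologation and carbonyl olefination replace alkenyl migration and metathesis, with no electrophilic halogen, setting out from 8. ClCH2Li (BrCH2Cl, n-BuLi, THF, −78 °C → rt) inserts CH2 with retention to give the (3S)-3-(Bpin-methyl)chroman F5, in which boron is no longer β to O1. NaBO3·4H2O in THF/H2O gives the [(3R)-chroman-3-yl]methanol F6. Dess–Martin periodinane buffered with NaHCO3 gives the (3S)-chroman-3-carbaldehyde F7, which is used at once.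
- **Return to the route:** The neutral stabilised ylide Ph3P=CHC(O)CH3 in CH2Cl2 converts F7 into the E-enone. The route is rejoined at 14, and step 8 is bypassed as well.

Further compounds
F1 | step 11 | (E)-4-[(3R)-8-(1,3-dioxolan-2-yl)-5-methoxy-7-(triisopropylsilyloxy)chroman-3-yl]but-3-enoic acid | COc1cc(O[Si](C(C)C)(C(C)C)C(C)C)c(C3OCCO3)c2c1C[C@H](/C=C/CC(=O)O)CO2
F2 | step 11 | (E)-4-[(3R)-8-(1,3-dioxolan-2-yl)-5-methoxy-7-(triisopropylsilyloxy)chroman-3-yl]but-3-enoyl chloride | COc1cc(O[Si](C(C)C)(C(C)C)C(C)C)c(C3OCCO3)c2c1C[C@H](/C=C/CC(=O)Cl)CO2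
F3 | step 6 | [(3S)-8-(1,3-dioxolan-2-yl)-5-methoxy-7-(triisopropylsilyloxy)chroman-3-yl]bis(isopinocampheyl)borane, isopinocampheyl groups from (+)-α-pinene | COc1cc(O[Si](C(C)C)(C(C)C)C(C)C)c(C3OCCO3)c2c1C[C@H](B([C@@H]3C[C@@H]4C[C@H]([C@H]3C)C4(C)C)[C@@H]3C[C@@H]4C[C@H]([C@H]3C)C4(C)C)CO2
F4 | step 6 | diethyl [(3S)-8-(1,3-dioxolan-2-yl)-5-methoxy-7-(triisopropylsilyloxy)chroman-3-yl]boronate | COc1cc(O[Si](C(C)C)(C(C)C)C(C)C)c(C3OCCO3)c2c1C[C@H](B(OCC)OCC)CO2
F5 | step 7 | (3S)-8-(1,3-dioxolan-2-yl)-5-methoxy-3-[(4,4,5,5-tetramethyl-1,3,2-dioxaborolan-2-yl)methyl]-7-(triisopropylsilyloxy)chroman | COc1cc(O[Si](C(C)C)(C(C)C)C(C)C)c(C3OCCO3)c2c1C[C@H](CB3OC(C)(C)C(C)(C)O3)CO2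
F6 | step 7 | [(3R)-8-(1,3-dioxolan-2-yl)-5-methoxy-7-(triisopropylsilyloxy)chroman-3-yl]methanol | COc1cc(O[Si](C(C)C)(C(C)C)C(C)C)c(C3OCCO3)c2c1C[C@H](CO)CO2
F7 | step 7 | (3S)-8-(1,3-dioxolan-2-yl)-5-methoxy-7-(triisopropylsilyloxy)chroman-3-carbaldehyde | COc1cc(O[Si](C(C)C)(C(C)C)C(C)C)c(C3OCCO3)c2c1C[C@H](C=O)CO2
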